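The runs come from a simulation on assumed constants, and the scatter is random.

The target is what the next flask is charged for, and the open choice is its catalyst: 15 µM, as on Friday and Wednesday, or 22 µM, as on Sunday.

| flask | substrate | catalyst | remark | time |
|---|---|---|---|---|
| Friday's | 5 mM | 15 µM | run made earlier |  |
| Wednesday's | 7.5 mM | 15 µM | run made earlier |  |
| Sunday's | 10 mM | 22 µM | run made earlier |  |
| flask | 10 mM | 15 µM |  | 3.0 min |

| run | time / min | target / % | isomer of the product / % |
|---|---|---|---|
| Friday's | 0.417 | 22.7 | 2.1 |
| Friday's | 1.00 | 43.0 | 0.1 |
| Friday's | 2.00 | 67.9 | 2.5 |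
| Friday's | 3.00 | 78.8 | 2.9 |
| Wednesday's | 0.833 | 40.2 | 0.5 |
| Wednesday's | 1.50 | 59.1 | 2.1 |
| Wednesday's | 2.50 | 73.2 | 1.8 |
| Wednesday's | 3.00 | 79.8 | 2.4 |
| Sunday's | 0.250 | 17.4 | 1.7 |
| Sunday's | 0.500 | 33.5 | 0 |
| Sunday's | 1.33 | 66.4 | 1.5 |
| Sunday's | 3.00 | 88.7 | 0.7 |

(each reading ± 1 percentage point)

* share of target in target plus isomer of the product at 2.0 s
* share of target in target plus isomer of the product at 3.0 min



Isomer of the product appears beside target from the first readings, with no clear growth relative to it, so the two paths are compared by their odds. The selectivity factor S is target formed over isomer formed, and its logarithm counts the powers of ten between the two paths. Summing the readings of each set gives: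

Friday and Wednesday: S = 32.3, lg S = 1.51

Sunday: S = 52.8, lg S = 1.72

Sunday's step of 0.210 lies near the step in lg[catalyst], 0.166, as if catalyst sped the target path and left the isomer path alone. But Sunday's isomer readings lie between 0% and 1.7% with a scatter of 1 percentage point, and that run differs from the others in substrate as well, so this is a hint and no measurement.

The share of target is S/(1+S), which I reckon at 97.0% for 15 µM and 98.1% for 22 µM. The extra catalyst goes with 1.1 points more share, but the share is not the amount: at 3.00 min target reads 88.7% on Sunday against 78.8% on Friday and 79.8% on Wednesday, so a choice made for target looks to that reading and not to the share. The flask is charged with 15 µM of catalyst and 10 mM of substrate, which matches Sunday's substrate and Friday's catalyst, and so it puts the hint to the test. With odds that hold from the start, I expect the same share at 2.0 s and 3.0 min.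

The forecast gives 97% (91% to 99.8%) at 2.0 s and 97% (95.3% to 98.6%) at 3.0 min, from “a parallel path with constant selectivity”.

The flask gives 98.6% and 98.5%.

    substrate + catalyst ⇌ target + catalyst, rate k1*[substrate]*[catalyst] forward; the back reaction follows from the equilibrium constant (K = 14.5, k = 672 M⁻¹ s⁻¹)
    substrate ⇌ isomer of the product (K = 0.670, k = 1.43 × 10⁻⁴ s⁻¹)

In the flask, substrate goes by the forward target path faster than by the forward isomer path, by a ratio of 70 at 0.858 min and 70 at 3.00 min, which is lg S = 1.85 against the 1.51 read from the runs. A neighbour flask charged with 3.70 µM of catalyst stands 0.608 lower on that scale, so S = 17.3 and a share of 94.5%, and that neighbour holds 94.6%.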